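**Analysis of the target**

The target 10 is 2,3,4,6-tetrabromo-1-methyl-1H-indole. It is a fully aromatic bicycle in which a benzene ring (ring A: C3a, C4, C5, C6, C7, C7a) is fused to a pyrrole ring (ring B: N1, C2, C3, C3a, C7a). N1 carries a methyl group and C2, C3, C4 and C6 each carry bromine. There is no stereocentre, so the whole problem is the regiochemistry of four C–Br bonds. The 2,3-dibromopyrrole part is electron-rich and sensitive to light, acid and wet electrophilic halogen, and the four C–Br bonds rule out organolithium reagents, low-valent transition metals and reducing conditions late in the route. The ring-B bromines sit where an indole reacts with electrophiles anyway. The ring-A bromines do not: bromination of the benzo ring of a 1-methylindole is directed mainly to C5 and C6, so the 4,6-pattern cannot be installed at the end. The strategy rests on two features. C3 is bonded to C3a and lies ortho to the nitrogen-bearing C7a, so it can be the formyl carbon of a benzaldehyde, and ring A with bromine at C4 and C6 and a leaving group at C7a is exactly the substitution of the aldehyde 1. The bromine at C2 can be derived from a carboxyl group, and that same group is what makes C2 nucleophilic enough to close the C2–C3 bond.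

**Retrosynthetic reasoning**

The C2–Br and C3–Br bonds of 10 are cut first. C3–Br is the normal product of electrophilic substitution on an indole. C2–Br is traced back to a C2 carboxylic acid, which an electrophilic bromine source can replace by ipso attack and decarboxylation. This leads to the acid 8, with the tribromo acid 9 as the stage between them. The gain is that ring A is never touched by a halogenating agent, so its pattern cannot be scrambled. The forward reaction has to deliver bromine twice to ring B only.

The acid 8 is taken back to its ethyl ester 6 by a C–O cleavage, passing through the carboxylate salt 7. The ester is needed because the ring-forming step uses ester enolate chemistry, which a free acid would not support.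

The C2–C3 bond of 6 is the key disconnection. Cutting here turns C3 into an aldehyde carbon and C2 into the alpha carbon of an N-aryl glycinate, which is compound 4. Cutting N1–C2 or C3–C3a instead would require a metal-catalysed coupling next to aryl bromides or an electrophilic closure onto a ring deactivated by two bromines. The forward reaction must deprotonate the glycinate CH2, add it to the ortho formyl group to give the adduct 5, and dehydrate 5 to the aromatic pyrrole ring.

The N1–C7a bond of 4 is cut last. The nitrogen arrives as the free amino ester 3, released in the flask from the hydrochloride 2, and it displaces the fluorine of aldehyde 1 by nucleophilic aromatic substitution. The ortho formyl group activates that carbon, and fluorine leaves much faster than bromine in an addition–elimination, so the two bromines of 1 become C4–Br and C6–Br unchanged.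

**Alternatives that were turned down**

Alternative 1: Ring A is opened at C3a–C4 and built onto a preformed 1-methylpyrrole, with oxygen at C4 and C6 standing in for bromine.
- Forward key step: the acyl Meldrum's acid A1 is heated at high dilution in a refluxing aromatic hydrocarbon. The dioxanedione ring fragments to an acylketene, the pyrrole beta-carbon attacks the ketene carbon, and enolisation of the cyclic 1,3-diketone gives the diol A2.
- For it: the closure is a thermal, reagent-free acylation; the 4,6-oxygen pattern follows from the chain with no regiochemical choice; the building blocks are cheap and halogen-free. On independence from a specialised polyhalogenated arene it is the stronger plan.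
- Against it: A2 is an electron-rich, easily oxidised dihydroxyindole. Each phenol must then be converted into a bromide by sulfonate activation and a metal-catalysed halide exchange, at two positions, before ring B can be brominated.
- Comparison: the hardest transformation comes late and the route is at least three steps longer. The chosen route has the ring-A bromines in place from the first step.

Alternative 2: Ring A is opened at C5–C6 and formed by a six-electron electrocyclisation of a triene whose central double bond is the C3a–C7a bond of a pyrrole.
- Forward key step: the triene A3 is heated near 180 °C with a carbonate base in a high-boiling chlorinated aromatic solvent. The CH2 and CBr2 termini join, and dehydrobromination across C5–C6 aromatises the ring to give A4.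
- For it: both ring-A bromines are placed by connectivity. A4 has C2 and C3 free, so the end is a plain double electrophilic bromination, which is more secure than an ipso-bromodecarboxylation. On that point it is stronger.
- Against it: A3 needs a pyrrole with two different bromovinyl groups at adjacent carbons, which takes several steps to assemble. The closure gives up pyrrole aromaticity in the transition state, hence the high temperature, and at that temperature the 1-bromovinyl group can lose HBr to an alkyne or polymerise.
- Comparison: the chosen route reaches the same ring system in two steps from catalogue compounds, by polar chemistry below 120 °C.

Alternative 3: Ring B is opened at C3–C3a and closed by an oxidative C–H/C–H coupling of the N-aryl enaminoate A5.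
- Forward key step: constant-current electrolysis of A5 at a graphite anode with an iodide mediator in an undivided cell joins the ester-bearing alkene carbon to an ortho aryl carbon, with hydrogen evolution at a platinum cathode, and gives A6.
- For it: A5 should come from one conjugate addition of a symmetric secondary aniline to a propiolate ester, and either ortho carbon gives the same 4,6-pattern. No chemical oxidant is consumed. A C3 carboxyl group is replaced by bromine at least as easily as a C2 one, so its endgame is as good or better.
- Against it: the new bond must form at an arene carbon flanked by bromine on a ring deactivated by two bromines, so the arene is a poor partner for an electrophilic or radical alkene carbon. Cathodic cleavage of aryl C–Br bonds is conceivable in an undivided cell, and dedicated equipment is needed.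
- Comparison: in the chosen strategy ring A carries the electrophile and is not the nucleophile, so its electron-poor character helps both the substitution and the closure.

Key step: step 2

**Route**

Step 1
Reactants: 1 2,4-dibromo-6-fluorobenzaldehyde; 2 sarcosine ethyl ester hydrochloride (ethyl N-methylglycinate hydrochloride)
Product: 4 ethyl N-(3,5-dibromo-2-formylphenyl)-N-methylglycinate, via ethyl N-methylglycinate 3 (not isolated)
Conditions: K2CO3 (2.5 equiv), DMSO, 55–60 °C
Reagents that add atoms: none
Why: Nucleophilic aromatic substitution by addition–elimination: K2CO3 frees the amine 3 from 2, which attacks the fluorine-bearing carbon of 1, the anionic adduct being stabilised by the ortho formyl group and inductively by the two meta bromines. Fluoride is displaced much faster than bromide because addition is rate-limiting, so both C–Br bonds should remain, and the moderate temperature is chosen so that 4 can be isolated before it cyclises.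

Step 2
Reactants: 4 ethyl N-(3,5-dibromo-2-formylphenyl)-N-methylglycinate
Product: 6 ethyl 4,6-dibromo-1-methyl-1H-indole-2-carboxylate, via ethyl 4,6-dibromo-3-hydroxy-1-methylindoline-2-carboxylate 5 (not isolated)
Conditions: K2CO3 (1.0 equiv), 4 Å molecular sieves, DMF (0.05 M), 100–110 °C
Reagents that add atoms: none
Why: K2CO3 reversibly deprotonates the CH2 of 4, the only acidic C–H site (alpha to the ester and to N1), and the enolate carbon (future C2) adds to the neighbouring formyl carbon (future C3) to give the alkoxide of 5. The closest known reaction type is the base-mediated intramolecular aldol (Knoevenagel-type) cyclocondensation of N-(2-formylaryl)glycine esters to indole-2-carboxylates. Ring B closes in a 5-(enolexo)-exo-trig mode, which is favoured. The adduct 5 then loses water by an E1cB sequence (deprotonation at C2, expulsion of hydroxide from C3); this is irreversible because it creates the aromatic pyrrole ring, so the reversible aldol equilibrium is drawn toward 6. No stereocentre remains in 6: the two centres of 5 form as a mixture and are both erased. The selectivity needed is chemoselectivity for intramolecular addition over intermolecular condensation and over ester cleavage; it is secured because the aldehyde cannot enolise and sits ortho to the nucleophile, the solution is dilute, and the sieves hold back the water released. The two C–Br bonds are inert to carbonate in DMF, and the ring-A bromine pattern is carried over unchanged from 1.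

Step 3
Reactants: 6 ethyl 4,6-dibromo-1-methyl-1H-indole-2-carboxylate
Product: 8 4,6-dibromo-1-methyl-1H-indole-2-carboxylic acid, via lithium 4,6-dibromo-1-methyl-1H-indole-2-carboxylate 7 (not isolated)
Conditions: LiOH·H2O (3 equiv), THF/MeOH/H2O, 40 °C; then 1 M HCl to pH 2
Reagents that add atoms: lithium hydroxide (used as its monohydrate), [Li+].[OH-]
Why: Ester saponification by acyl substitution on an unhindered heteroaryl ethyl ester; hydroxide at 40 °C should not attack the unactivated aryl bromides, and acidification of the lithium salt 7 should precipitate the acid 8.

Step 4
Reactants: 8 4,6-dibromo-1-methyl-1H-indole-2-carboxylic acid
Product: 10 2,3,4,6-tetrabromo-1-methyl-1H-indole, via 3,4,6-tribromo-1-methyl-1H-indole-2-carboxylic acid 9 (not isolated)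
Conditions: NBS (2.2 equiv), LiOAc (0.1 equiv), dry DMF, 0 °C to rt, dark
Reagents that add atoms: N-bromosuccinimide, O=C1CCC(=O)N1Br
Why: Electrophilic aromatic substitution followed by ipso-bromodecarboxylation (halodecarboxylation of an electron-rich heteroaryl carboxylic acid, an ionic Hunsdiecker-type process): the first equivalent of NBS brominates C3, the most nucleophilic position of 8, to give 9; the second attacks ring B ipso to the carboxyl group at C2, and the carboxylate, kept available by catalytic LiOAc, leaves as CO2 in place of a proton to restore aromaticity. Ring A is deactivated by its two bromines, so C5 and C7 should not compete, and dry conditions avoid hydrolytic oxidation of the 2,3-dibromoindole.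

**Compound list**

1 | 2,4-dibromo-6-fluorobenzaldehyde | O=Cc1c(F)cc(Br)cc1Br | starting material
2 | sarcosine ethyl ester hydrochloride (ethyl N-methylglycinate hydrochloride) | CCOC(=O)CNC.Cl | starting material
3 | ethyl N-methylglycinate (free base) | CCOC(=O)CNC | intermediate
4 | ethyl N-(3,5-dibromo-2-formylphenyl)-N-methylglycinate | CCOC(=O)CN(C)c1cc(Br)cc(Br)c1C=O | intermediate
5 | ethyl 4,6-dibromo-3-hydroxy-1-methylindoline-2-carboxylate (racemic; cis and trans isomers, configuration not controlled) | CCOC(=O)C1N(C)c2cc(Br)cc(Br)c2C1O | intermediate
6 | ethyl 4,6-dibromo-1-methyl-1H-indole-2-carboxylate | CCOC(=O)c1cc2c(Br)cc(Br)cc2n1C | intermediate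
7 | lithium 4,6-dibromo-1-methyl-1H-indole-2-carboxylate | [Li+].[O-]C(=O)c1cc2c(Br)cc(Br)cc2n1C | intermediate
8 | 4,6-dibromo-1-methyl-1H-indole-2-carboxylic acid | OC(=O)c1cc2c(Br)cc(Br)cc2n1C | intermediate
9 | 3,4,6-tribromo-1-methyl-1H-indole-2-carboxylic acid | OC(=O)c1c(Br)c2c(Br)cc(Br)cc2n1C | intermediate
10 | 2,3,4,6-tetrabromo-1-methyl-1H-indole | Cn1c(Br)c(Br)c2c(Br)cc(Br)cc21 | target

**Step count and risks**

Total step count: 4. Longest linear sequence: 4 steps (one linear route from 1 and 2).

Step 2 (key step).
- What may go wrong: the water released in the condensation can saponify the ester in hot carbonate/DMF, and the resulting carboxylate no longer enolises, so closure stalls. The formyl group is twisted out of the ring plane by its two ortho substituents, so the aldol equilibrium may lie back on the side of 4 and dehydration may be slow. On long heating, amine formed by breakdown of DMF can displace the bromine ortho or para to the still-present aldehyde.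
- Fallback: the bond formation and the dehydration are separated. Setting out from 4, the enolate is generated with KOt-Bu in THF at −20 °C and the mixture is quenched cold with acetic acid, so that 5 is isolated as its diastereomer mixture. Then 5 is dehydrated with catalytic p-toluenesulfonic acid in toluene at 60 °C. Ionisation at C3 is assisted by the ortho amino group, and loss of the C2 proton gives the aromatic ring. The sequence comes back to the route at 6 and needs no compound outside the list (entry F0).

Step 4.
- What may go wrong: the reaction may stop after the first bromination, because ring B of 9 is deactivated by three bromines and the carboxyl group, and C2 is flanked by the N-methyl group and the C3 bromine. Forcing it with excess reagent risks over-bromination at C5 or C7, or oxidation of ring B if moisture is present.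
- Fallback: the carboxyl group is removed as a proton before any bromine is introduced. Setting out from 8, protodecarboxylation with Ag2CO3 (0.1 equiv) and acetic acid in DMSO at 120 °C should give 4,6-dibromo-1-methyl-1H-indole F1 (the same structure as A4). F1 is then brominated at C3 and C2 by ordinary electrophilic substitution with NBS (2.1 equiv) in THF at 0 °C to rt, coming back to the route at 10.

Step 1.
- What may go wrong: the substitution may be sluggish because the secondary amino ester is bulky and only moderately nucleophilic and the reacting carbon lies next to a crowded formyl group. Meanwhile the free amino ester 3 can self-condense to a diketopiperazine, and reversible iminium formation at the aldehyde ties up both partners. Higher temperature would start premature cyclisation and attack at the bromine-bearing carbons.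
- Fallback: the nitrogen is introduced with a smaller nucleophile and the acetate arm is added afterwards. Setting out from 1, methylamine (THF solution, excess) with K2CO3 in DMSO at rt, followed by an acidic aqueous work-up to hydrolyse any N-methylimine, should give 2,4-dibromo-6-(methylamino)benzaldehyde F2. F2 is N-alkylated with ethyl bromoacetate (K2CO3, NaI, DMF, 80 °C), coming back to the route at 4. Any 4 that closes under these conditions is 6 formed early.

**Further compounds**

F0 | step 2 | none | none
F1 | step 4 | 4,6-dibromo-1-methyl-1H-indole | Cn1ccc2c(Br)cc(Br)cc21
F2 | step 1 | 2,4-dibromo-6-(methylamino)benzaldehyde | CNc1cc(Br)cc(Br)c1C=O
A1 | alternative 1 | 2,2-dimethyl-5-[2-(1-methyl-1H-pyrrol-2-yl)acetyl]-1,3-dioxane-4,6-dione | CC1(C)OC(=O)C(C(=O)Cc2cccn2C)C(=O)O1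
A2 | alternative 1 | 1-methyl-1H-indole-4,6-diol | Cn1ccc2c(O)cc(O)cc21
A3 | alternative 2 | 3-(1-bromoethenyl)-2-(2,2-dibromoethenyl)-1-methyl-1H-pyrrole | C=C(Br)c1ccn(C)c1C=C(Br)Br
A4 | alternative 2 | 4,6-dibromo-1-methyl-1H-indole | Cn1ccc2c(Br)cc(Br)cc21
A5 | alternative 3 | methyl (E)-3-[(3,5-dibromophenyl)(methyl)amino]prop-2-enoate | COC(=O)/C=C/N(C)c1cc(Br)cc(Br)c1
A6 | alternative 3 | methyl 4,6-dibromo-1-methyl-1H-indole-3-carboxylate | COC(=O)c1cn(C)c2cc(Br)cc(Br)c12
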